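Take the flask one process at a time, and reckon only the correction to the big number.

    J + L + Q → L + E (k1 = 650 /M²/s)
    J + L + Z → L + D (k2 = 77 /M²/s)
    Q ⇌ Z (k3 = 0.017 /s)
    2 L → L2 (k4 = 30 /M/s)

Q 0.43 M; J 0.258 M (fed, over 15 s); L 0.52 mM; Z 0.43 M; time 10 min

- L is single-handed; Q and Z are mirror images of each other, charged as a racemate, each of them at the stated concentration
- a doubled species enters its step squared and goes two at a time
- the reaction counts as stopped when no species that holds the Q and Z together changes by six tenths of a point or more over the second half of the time
- run time (flask): 10 min

- why nothing more happens at 10 min, or that something still does (forward and back rates have come level / it is still moving / all of Q has reacted / J has run out first / no working catalyst is left)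
- how much E there is at 10 min, in percent of the Q and Z together charged
- how much Z there is at 10 min, in percent of the Q and Z together charged
- how much D there is at 10 min, in percent of the Q and Z together charged

I begin with the main step alone, J + L + Q to E. Each J spent makes one E, and J is charged at less than Q, so J is the limiting reagent and E can reach 30.0 % of the Q and Z together.

Now I add the step from Z to D, which competes for the same J. Both steps carry [L], so while [Q] equals [Z] their rates stand as their constants, 650 /M²/s to 77 /M²/s, a selectivity factor of 8.44. The part of the J spent that ends in E while [Q] equals [Z], the E share, is the first constant over the sum of both: 89.4 %. D is then the small correction, 3.18 %, and E is 26.8 %.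

Then comes the rest. The forward half-life of Q to Z is 0.68 min, shorter than the run, so I let what J leaves even out, and Z stands at 35.0 %. The feed of 15 s is shorter than that half-life, so I expect Q to lag behind Z early and E to fall a little under my figure. By dimerisation alone the first half-life of L is 0.534 min, but the half-life of J by the main step alone, at the charged [L] and [Q], is 0.0795 min, which is shorter, so I expect J to go first.

The forecast says J has run out first, with E 25.8 %, Z 35 % and D 4.2 %. Its E is lower than mine, on the ground that the preference is “slightly eroded by Q depletion and partly restored by racemisation”.

The simulation gives J has run out first, with J at 0 % of its charge, E 26.3 %, Z 35.0 % and D 3.73 %. In this flask E over E plus D comes to 87.6 %, below the E share of 89.4 %, and the rate to E over the rate to D reads 6.8 at 0.251 min, against 8.44 for the constants, with Q at 37.9 % and Z at 47.2 % at 0.250 min. In the neighbour flask with 0.065 M of J, the E share times that J charge over the Q and Z together gives 6.76 %, and that flask holds 6.73 % of E.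

Its constants were chosen freely; the flask was simulated.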